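The pyranone ring (ring C) is opened at O1–C2 and C4–C4a. The feature exploited is that O1 and C4a are ortho neighbours on ring A, a latent C,O-dinucleophile, while C4 and C2 of the three-carbon chain are an acyl and a benzylic electrophile. An Evans syn-glycolate aldol fixes C3 and a C2 carbinol, stored as Weinreb amide and tosylate. In the key step an ortho-lithiated lithium phenoxide, made from a symmetric bromophenol, acylates at C4 and, while C4 stays a chelated tetrahedral adduct, O1 displaces the C2 tosylate with inversion, closing ring C as the 2,3-trans isomer. One boron trichloride step then frees the three phenols.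

Key step: step 7

Assumption: the O-benzylated aldehydes 4 and 9 are taken as catalogue compounds; each is otherwise one benzylation away from 3-hydroxy-4,5-dimethoxybenzaldehyde or syringaldehyde.

**Route**

Step 1
Reactants: 1 (R)-4-benzyloxazolidin-2-one; 2 methoxyacetyl chloride
Product: 3 (R)-4-benzyl-3-(2-methoxyacetyl)oxazolidin-2-one
Conditions: n-BuLi, THF, −78 °C; then 2, −78 → 0 °C
Reagents that add atoms: none
Why: N-acylation of the lithiated oxazolidinone by the acid chloride is the standard loading of an Evans auxiliary and creates no new stereocentre.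

Step 2
Reactants: 3 (R)-4-benzyl-3-(2-methoxyacetyl)oxazolidin-2-one; 4 3-(benzyloxy)-4,5-dimethoxybenzaldehyde
Product: 6 (R)-4-benzyl-3-[(2R,3S)-3-[3-(benzyloxy)-4,5-dimethoxyphenyl]-3-hydroxy-2-methoxypropanoyl]oxazolidin-2-one, via Z-dibutylboron enolate 5 (not isolated)
Conditions: Bu2BOTf, Et3N, CH2Cl2, −78 → 0 °C; then 4, −78 → 0 °C; pH 7 buffer, MeOH, H2O2, 0 °C
Reagents that add atoms: none
Why: In this Evans boron aldol the Z-enolate 5 should react through a closed chair (Zimmerman–Traxler) transition state on the face away from the benzyl group of the (R)-auxiliary, giving the 2,3-syn adduct with (2R) at the methoxy-bearing carbon and (3S) at the carbinol carbon.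

Step 3
Reactants: 6 (R)-4-benzyl-3-[(2R,3S)-3-[3-(benzyloxy)-4,5-dimethoxyphenyl]-3-hydroxy-2-methoxypropanoyl]oxazolidin-2-one
Product: 7 (2R,3S)-3-[3-(benzyloxy)-4,5-dimethoxyphenyl]-3-hydroxy-N,2-dimethoxy-N-methylpropanamide
Conditions: Me(MeO)NH·HCl, AlMe3, CH2Cl2, −20 → 0 °C; cold dilute aq. HCl work-up
Reagents that add atoms: N,O-dimethylhydroxylamine hydrochloride, CNOC.Cl
Why: Aluminium amide transamination (Weinreb amide formation), assisted by the free β-hydroxyl, should cleave the auxiliary at the exocyclic carbonyl without touching either stereocentre.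

Step 4
Reactants: 7 (2R,3S)-3-[3-(benzyloxy)-4,5-dimethoxyphenyl]-3-hydroxy-N,2-dimethoxy-N-methylpropanamide
Product: 8 (2R,3S)-3-[3-(benzyloxy)-4,5-dimethoxyphenyl]-N,2-dimethoxy-N-methyl-3-(tosyloxy)propanamide
Conditions: Ts2O, Et3N, DMAP (cat.), CH2Cl2, −20 → 0 °C; used without chromatography
Reagents that add atoms: p-toluenesulfonic anhydride, Cc1ccc(cc1)S(=O)(=O)OS(=O)(=O)c1ccc(C)cc1
Why: O-sulfonylation with the anhydride (no chloride present) forms only an O–S bond, so the carbinol configuration is retained, the inductively deactivated benzylic tosylate should survive direct use, and a tosylate is chosen because it has no acidic α-hydrogen for the aryllithium of step 7 to remove.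

Step 5
Reactants: 9 4-(benzyloxy)-3,5-dimethoxybenzaldehyde
Product: 11 4-(benzyloxy)-3,5-dimethoxyphenol, via aryl formate 10 (not isolated)
Conditions: mCPBA, CH2Cl2, 0 °C → rt; then K2CO3, MeOH, rt
Reagents that add atoms: mCPBA, OOC(=O)c1cccc(Cl)c1
Why: In this Baeyer–Villiger oxidation the electron-rich aryl group migrates to give formate 10, which is methanolysed in the same flask to the phenol.

Step 6
Reactants: 11 4-(benzyloxy)-3,5-dimethoxyphenol
Product: 12 4-(benzyloxy)-2-bromo-3,5-dimethoxyphenol
Conditions: NBS (1.0 equiv), CH2Cl2, −40 → 0 °C, dark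
Reagents that add atoms: N-bromosuccinimide, O=C1CCC(=O)N1Br
Why: Electrophilic aromatic bromination goes ortho to the hydroxyl, and since the para position is blocked and the two ortho positions are equivalent by symmetry, only this monobromide can form.

Step 7
Reactants: 12 4-(benzyloxy)-2-bromo-3,5-dimethoxyphenol; 8 (2R,3S)-3-[3-(benzyloxy)-4,5-dimethoxyphenyl]-N,2-dimethoxy-N-methyl-3-(tosyloxy)propanamide
Product: 16 (2R,3R)-6-(benzyloxy)-2-[3-(benzyloxy)-4,5-dimethoxyphenyl]-3,5,7-trimethoxychroman-4-one, via aryllithium phenoxide dianion 13 (not isolated), via open tetrahedral adduct 14 (not isolated), via cyclised lithium hemiaminal 15 (not isolated)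
Conditions: 12, n-BuLi (2.05 equiv), THF, −78 °C; then 8, −78 → −40 °C; DMPU, → 0 °C; 1 M HCl, 0 °C
Reagents that add atoms: none
Why: Proposed new method: a convergent anionic [3+3] annulation whose closest known reaction types are the Weinreb ketone synthesis with ortho-lithiated lithium phenoxides (from 2-bromophenols and two equivalents of n-BuLi) and the intramolecular Williamson (phenoxide SN2) closure of chromans, which have not been run as one cascade onto a β-sulfonyloxy amide. Deprotonation and bromine–lithium exchange turn 12 into the C,O-dianion 13, whose carbanion at C4a adds to the amide carbonyl (C4) of 8 to give the chelated tetrahedral adduct 14; on warming with DMPU the phenoxide O1 displaces the tosylate at C2 to give 15, and the acid quench collapses the N,O-acetal to the ketone. Ring C closes in the 6-exo-tet mode. C3 is carried unchanged from the aldol, and C2 is set by stereospecific SN2 inversion of the (S)-tosylate, which gives (2R) with the aryl group trans to the C3 methoxyl. The step needs C-acylation before any alkylation and no β-elimination: the bromine fixes the site of C–C bond formation, the aryllithium is far more nucleophilic than the lithium phenoxide at −78 °C, and because C4 stays a tetrahedral alkoxide until the quench there is no enolisable ketone beside the leaving group. Elimination to a chalcone followed by non-selective oxa-Michael closure should therefore be shut off.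

Step 8
Reactants: 16 (2R,3R)-6-(benzyloxy)-2-[3-(benzyloxy)-4,5-dimethoxyphenyl]-3,5,7-trimethoxychroman-4-one
Product: 17 (2R,3R)-5,6-dihydroxy-2-(3-hydroxy-4,5-dimethoxyphenyl)-3,7-dimethoxychroman-4-one (CNP0075601.1)
Conditions: BCl3 (excess), pentamethylbenzene, CH2Cl2, −78 → 0 °C; MeOH, then water; argon
Reagents that add atoms: none
Why: In this Lewis acid dealkylation BCl3 with pentamethylbenzene as cation scavenger should cleave both aryl benzyl ethers at low temperature, while the boron chelate between the C4 carbonyl and the peri 5-methoxyl activates only that methyl ether, so the 7-, 4'- and 5'-aryl methyl ethers, the aliphatic 3-methyl ether and both stereocentres should survive at or below 0 °C.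

**Compound list**

1 | (R)-4-benzyloxazolidin-2-one | O=C1N[C@H](Cc2ccccc2)CO1 | starting material
2 | methoxyacetyl chloride | COCC(=O)Cl | starting material
3 | (R)-4-benzyl-3-(2-methoxyacetyl)oxazolidin-2-one | COCC(=O)N1[C@H](Cc2ccccc2)COC1=O | intermediate
4 | 3-(benzyloxy)-4,5-dimethoxybenzaldehyde | O=Cc1cc(OCc2ccccc2)c(OC)c(OC)c1 | starting material
5 | Z-dibutylboron enolate of 3 (not isolated) | CO/C=C(\OB(CCCC)CCCC)N1[C@H](Cc2ccccc2)COC1=O | intermediate
6 | (R)-4-benzyl-3-[(2R,3S)-3-[3-(benzyloxy)-4,5-dimethoxyphenyl]-3-hydroxy-2-methoxypropanoyl]oxazolidin-2-one | O=C([C@H](OC)[C@@H](O)c1cc(OCc2ccccc2)c(OC)c(OC)c1)N1[C@H](Cc2ccccc2)COC1=O | intermediate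
7 | (2R,3S)-3-[3-(benzyloxy)-4,5-dimethoxyphenyl]-3-hydroxy-N,2-dimethoxy-N-methylpropanamide | CON(C)C(=O)[C@H](OC)[C@@H](O)c1cc(OCc2ccccc2)c(OC)c(OC)c1 | intermediate
8 | (2R,3S)-3-[3-(benzyloxy)-4,5-dimethoxyphenyl]-N,2-dimethoxy-N-methyl-3-(tosyloxy)propanamide | CON(C)C(=O)[C@H](OC)[C@@H](OS(=O)(=O)c1ccc(C)cc1)c1cc(OCc2ccccc2)c(OC)c(OC)c1 | intermediate
9 | 4-(benzyloxy)-3,5-dimethoxybenzaldehyde | O=Cc1cc(OC)c(OCc2ccccc2)c(OC)c1 | starting material
10 | 4-(benzyloxy)-3,5-dimethoxyphenyl formate (not isolated) | O=COc1cc(OC)c(OCc2ccccc2)c(OC)c1 | intermediate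
11 | 4-(benzyloxy)-3,5-dimethoxyphenol | Oc1cc(OC)c(OCc2ccccc2)c(OC)c1 | intermediate
12 | 4-(benzyloxy)-2-bromo-3,5-dimethoxyphenol | Oc1cc(OC)c(OCc2ccccc2)c(OC)c1Br | intermediate
13 | lithium 4-(benzyloxy)-2-lithio-3,5-dimethoxyphenoxide (not isolated) | [Li]Oc1cc(OC)c(OCc2ccccc2)c(OC)c1[Li] | intermediate
14 | dilithium salt of the open tetrahedral adduct of 13 and 8, chain configuration of 8 retained, carbinolamine carbon undefined (not isolated) | [Li]Oc1cc(OC)c(OCc2ccccc2)c(OC)c1C(O[Li])(N(C)OC)[C@H](OC)[C@@H](OS(=O)(=O)c1ccc(C)cc1)c1cc(OCc2ccccc2)c(OC)c(OC)c1 | intermediate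
15 | lithium (2R,3R)-6-(benzyloxy)-2-[3-(benzyloxy)-4,5-dimethoxyphenyl]-3,5,7-trimethoxy-4-[methoxy(methyl)amino]chroman-4-olate, C4 undefined (not isolated) | COc1cc2c(c(OC)c1OCc1ccccc1)C(O[Li])(N(C)OC)[C@H](OC)[C@@H](c1cc(OCc3ccccc3)c(OC)c(OC)c1)O2 | intermediate
16 | (2R,3R)-6-(benzyloxy)-2-[3-(benzyloxy)-4,5-dimethoxyphenyl]-3,5,7-trimethoxychroman-4-one | COc1cc2c(c(OC)c1OCc1ccccc1)C(=O)[C@H](OC)[C@@H](c1cc(OCc3ccccc3)c(OC)c(OC)c1)O2 | intermediate
17 | (2R,3R)-5,6-dihydroxy-2-(3-hydroxy-4,5-dimethoxyphenyl)-3,7-dimethoxychroman-4-one | COc1cc2c(c(O)c1O)C(=O)[C@H](OC)[C@@H](c1cc(O)c(OC)c(OC)c1)O2 | target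

**Step count and risks**

Total step count: 8. Longest linear sequence: 6 steps (steps 1, 2, 3, 4, 7, 8); the ring A branch (steps 5 and 6) joins at step 7.

Steps most likely to fail:

1. Step 7 (proposed new method). The hindered aryllithium may act as a base instead of adding to the amide, causing β-elimination of the sulfonate. The tetrahedral adduct may also collapse before ring closure, so that elimination and non-selective reclosure erode the enantiomeric purity, or the lithium phenoxide may displace too slowly. The fallback sets out from 7 and 12 and comes back at 16, using known chemistry only. Alcohol 7 is first turned into its magnesium alkoxide with i-PrMgCl (1 equiv, THF, −20 °C), and the dianion 13 made from 12 as in step 7 is added. Aqueous work-up should give the hydroxy ketone (2R,3S)-1-[3-(benzyloxy)-6-hydroxy-2,4-dimethoxyphenyl]-3-[3-(benzyloxy)-4,5-dimethoxyphenyl]-3-hydroxy-2-methoxypropan-1-one F1. An intramolecular Mitsunobu reaction (PPh3, DIAD, THF, 0 °C) should then close O1–C2 with inversion to give 16.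

2. Step 4. The benzylic sulfonate may ionise or eliminate during formation or handling, which would scramble the configuration at the future C2. The fallback sets out from 7 and 12 and comes back at 16 without any sulfonate. An intermolecular Mitsunobu etherification of phenol 12 with alcohol 7 (PPh3, DIAD, toluene, 0 °C) should give, with inversion, the aryl ether (2R,3R)-3-[4-(benzyloxy)-2-bromo-3,5-dimethoxyphenoxy]-3-[3-(benzyloxy)-4,5-dimethoxyphenyl]-N,2-dimethoxy-N-methylpropanamide F2. A Parham cyclisation (n-BuLi, THF, −100 → −78 °C; bromine–lithium exchange, then intramolecular attack on the Weinreb amide) should then form C4–C4a and give 16.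

3. Step 8. Dealkylation may overrun to the hindered 4'-methyl ether or the 3-methyl ether, or the Lewis acid may open ring C. The fallback sets out from 16 and comes back at 17 in two orthogonal operations. Chelation-controlled cleavage of the peri methyl ether alone (MgI2·OEt2, THF, 50 °C) should give (2R,3R)-6-(benzyloxy)-2-[3-(benzyloxy)-4,5-dimethoxyphenyl]-5-hydroxy-3,7-dimethoxychroman-4-one F3. Neutral hydrogenolysis of both benzyl ethers (H2, Pd/C, EtOAc) should then give 17.

**Further compounds**

F1 | step 7 | (2R,3S)-1-[3-(benzyloxy)-6-hydroxy-2,4-dimethoxyphenyl]-3-[3-(benzyloxy)-4,5-dimethoxyphenyl]-3-hydroxy-2-methoxypropan-1-one | COc1cc(O)c(c(OC)c1OCc1ccccc1)C(=O)[C@H](OC)[C@@H](O)c1cc(OCc2ccccc2)c(OC)c(OC)c1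
F2 | step 4 | (2R,3R)-3-[4-(benzyloxy)-2-bromo-3,5-dimethoxyphenoxy]-3-[3-(benzyloxy)-4,5-dimethoxyphenyl]-N,2-dimethoxy-N-methylpropanamide | CON(C)C(=O)[C@H](OC)[C@H](Oc1cc(OC)c(OCc2ccccc2)c(OC)c1Br)c1cc(OCc2ccccc2)c(OC)c(OC)c1
F3 | step 8 | (2R,3R)-6-(benzyloxy)-2-[3-(benzyloxy)-4,5-dimethoxyphenyl]-5-hydroxy-3,7-dimethoxychroman-4-one | COc1cc2c(c(O)c1OCc1ccccc1)C(=O)[C@H](OC)[C@@H](c1cc(OCc3ccccc3)c(OC)c(OC)c1)O2
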